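Take one stirred vessel and settle how the starting material goes into it.

common to all: free enzyme 0.050 µM; added ligand 0.072 µM; time 1.0 min
- oak: starting material 5.0 × 10⁻⁴ M; second substrate 0.500 mM; everything together at the start
- alder: starting material 5.0 × 10⁻⁴ M (fed, over 50 s); second substrate 0.500 mM; all else is in the flask from the start; the feed brings no volume worth counting
- larch: starting material 5.0 × 10⁻⁴ M (in portions, 4, over 50 s); second substrate 0.500 mM; first portion at the start, last at 50 s
- birch: starting material 5.0 × 10⁻⁴ M; second substrate 0.500 mM (fed, over 50 s); all else is in the flask from the start; the feed brings no volume worth counting

    starting material + free enzyme ⇌ first complex (K1 = 3500 L mol⁻¹, k1 = 3.6 × 10⁶ L mol⁻¹ s⁻¹)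
    first complex → loaded enzyme + first product (k2 = 10000 s⁻¹)
    second substrate + loaded enzyme ⇌ second complex (K3 = 3600 L mol⁻¹, k3 = 3.0 × 10⁷ L mol⁻¹ s⁻¹)
    second complex → free enzyme + target (k4 = 480 s⁻¹)
    free enzyme + added ligand ⇌ idle complex, settled at all times (K5 = 3.0 × 10⁷ L mol⁻¹)
    starting material + target → side product (k6 = 32 L mol⁻¹ s⁻¹)
    crystals ⇌ target, rate k7*(cs7 - [target]) while solid is left; crystals form when [target] > cs7 (cs7 = 0.18 mM, k7 = 0.12 s⁻¹)

- percent here means starting material units held: one side product counts as two
- what is said of target includes crystals
- crystals is a solid; its amount is given per volume of the solution
- run time (oak): 1.0 min

- the flask that comes out highest in amount of side product, in percent of the starting material charged, or "all alike" when all lie within 1.5 percentage points (oak / alder / larch / birch / all alike)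
- side product at the end, in percent of the starting material charged, oak
- side product at the end, in percent of the starting material charged, alder
- side product at the end, in percent of the starting material charged, larch
- side product at the end, in percent of the starting material charged, birch

Count the run in one lifetime. With target dissolved at its solubility, the side reaction is pseudo-first-order in starting material, so define the saturation lifetime, 174 s: the mean time a molecule of starting material lasts against the side reaction at that [target]. Use this rule, with [target] held at solubility: side product in percent is two, for the units each side product holds, times mean [starting material] over the charge, times saturated time over the lifetime.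

Now find the saturated time in oak. Reckon one round of the catalyst at 0.00500 s, with starting material, added ligand and second substrate each held at its charge. That gives a pace of 10.0 µM s⁻¹. Held at this pace, my reckoning brings [target] to solubility at 18.0 s, earlier than the end of the run, and uses up the charge at 50.0 s. Take the filling stretch at a mean [target] of a 0.5 fraction of solubility, and let [starting material] fall in a straight line. My reckoning then puts oak at 20.3%.

Next, decide the dosing. A steady feed over 50 s, as in alder, delivers 10.0 µM s⁻¹, which about matches that pace, so expect a lower mean [starting material] during the dosing in alder than in oak. Dose the starting material, then. Feeding the second substrate instead, as in birch, leaves the charge of starting material, 5.0 × 10⁻⁴ M, in the vessel at the start.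

The forecast also favours dosing the starting material, but its oak figure stands higher than mine. It names oak as highest, with 25% for oak, 16.5% for alder, 17.5% for larch and 23.5% for birch, and its ground is that the side reaction is “worst when starting material is abundant while target is high”.

Oak comes out highest at 24.8%, against 16.3% for alder, 14.8% for larch and 22.8% for birch. Mean [starting material] over the first 50 s reads 2.79 × 10⁻⁴ M in oak and 1.40 × 10⁻⁴ M in alder. Put through the saturation lifetime as if [target] stood at solubility for that whole stretch, oak's reading gives 32.1%, which is more than the 24.8% oak holds at the end. Alder's reading, taken the same way, gives 16.1%, and alder holds 16.3% at the end.

The constants are invented; the result is computed.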